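**Plan**

1. Retrosynthetic cuts: the C15–O ester bond (C30 acid), then C12–C13 (alkyl–alkenyl coupling), the 7,8-alkene back to a C7 ketone, then C5–C10 and C8–C9 together, then C5=C6 (olefination) and C3–C4 (aldol), back to the ozonolysis aldehyde of geranyl acetate.
2. Enabling feature: ring B of the trans-decalin is a cyclohexene whose C5–C10 and C8–C9 bonds flank the quaternary C10 (angular methyl) and the side-chain carbon C9. With oxygen placed at C7 it is the retron of a [4+2] addition between a C5=C6–C7(OSi)=C8 diene and a C9=C10 enal joined through C1–C4.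
3. Forward order: the acyclic C1–C11 chain is built first; rings A and B close in one operation; then C12 is added, the 7,8-alkene is set through an enol triflate, C13–C16 are coupled on, the acid is attached and the silyl groups are removed.
4. Stereochemistry: C3 from a reagent-controlled Mukaiyama aldol; C5, C9 and C10 from the cycloaddition (enal geometry, endo chair transition state, equatorial C3 silyloxy group); 13E from an (E)-enol triflate coupled with retention.

Key step: step 11

Remark: labdane numbering is used for ring compounds; the target is 3R,5S,9R,10S (C20, C11 and the 3-oxygen on one face, H-5 and H-9 on the other). Ring descriptors of intermediates change only through CIP priorities, never through inversion. TBS = tert-butyldimethylsilyl, Tf = trifluoromethanesulfonyl.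
Assumption: the borane complex of N-tosyl-L-valine is taken to give the 3R aldol with this unbranched aldehyde; the D-valine reagent is the mirror-image alternative.
Assumption: 12-bromododecan-1-ol and 18-bromooctadecanoic acid are purchased, and the C30 hydroxy acid is assembled from them instead of being bought.

**Route**

Step 1
Reactants: 1 geranyl acetate
Product: 3 (2E)-3-methyl-6-oxohex-2-en-1-yl acetate, via ozonide 2 (not isolated)
Conditions: O3 (1 equiv, Sudan Red 7B end point), CH2Cl2, −78 °C; then Me2S, −78 °C to rt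
Reagents that add atoms: ozone, [O-][O+]=O
Why: Chemoselective ozonolysis, in which the electron-rich 6,7-alkene reacts well before the 2,3-alkene deactivated by the allylic acetoxy group, and reductive work-up of the ozonide releases the aldehyde.

Step 2
Reactants: 3 (2E)-3-methyl-6-oxohex-2-en-1-yl acetate; 4 1-methoxy-2-methyl-1-(trimethylsilyloxy)prop-1-ene
Product: 5 methyl (3R,6E)-8-acetoxy-3-hydroxy-2,2,6-trimethyloct-6-enoate
Conditions: N-Ts-L-valine (1.1 equiv), BH3·THF (1.0 equiv), CH2Cl2, 0 °C to rt; then 3 and 4, −78 °C; pH 7 buffer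
Reagents that add atoms: none
Why: Enantioselective Mukaiyama aldol addition promoted by the oxazaborolidinone formed in the flask, in which the boron-bound aldehyde is shielded on one face so that the ketene acetal adds to the other and sets C3 as R.

Step 3
Reactants: 5 methyl (3R,6E)-8-acetoxy-3-hydroxy-2,2,6-trimethyloct-6-enoate
Product: 6 methyl (3R,6E)-8-acetoxy-3-(TBSO)-2,2,6-trimethyloct-6-enoate
Conditions: TBSOTf, 2,6-lutidine, CH2Cl2, −78 °C to 0 °C
Reagents that add atoms: tert-butyldimethylsilyl trifluoromethanesulfonate, CC(C)(C)[Si](C)(C)OS(=O)(=O)C(F)(F)F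
Why: O-silylation with the silyl triflate, which is reactive enough for the hindered secondary alcohol next to the quaternary carbon and blocks retro-aldol cleavage in later basic steps.

Step 4
Reactants: 6 methyl (3R,6E)-8-acetoxy-3-(TBSO)-2,2,6-trimethyloct-6-enoate
Product: 7 (2E,6R)-6-(TBSO)-3,7,7-trimethyloct-2-ene-1,8-diol
Conditions: i-Bu2AlH (5 equiv), CH2Cl2, −78 °C to 0 °C; aq. potassium sodium tartrate
Reagents that add atoms: none
Why: Exhaustive hydride reduction, which takes the hindered methyl ester to the neopentyl alcohol and necessarily cleaves the acetate, leaving silyl ether and alkene untouched.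

Step 5
Reactants: 7 (2E,6R)-6-(TBSO)-3,7,7-trimethyloct-2-ene-1,8-diol
Product: 8 (2E,6R)-6-(TBSO)-8-hydroxy-3,7,7-trimethyloct-2-en-1-yl 2,2-dimethylpropanoate
Conditions: PivCl (1.05 equiv), pyridine, CH2Cl2, −20 °C
Reagents that add atoms: pivaloyl chloride, CC(C)(C)C(Cl)=O
Why: Selective acylation, since the unhindered allylic hydroxyl reacts far faster than the neopentyl hydroxyl flanked by the quaternary carbon, and the pivalate (no α-hydrogen) withstands the basic steps that follow.

Step 6
Reactants: 8 (2E,6R)-6-(TBSO)-8-hydroxy-3,7,7-trimethyloct-2-en-1-yl 2,2-dimethylpropanoate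
Product: 9 (2E,6R)-6-(TBSO)-3,7,7-trimethyl-8-oxooct-2-en-1-yl 2,2-dimethylpropanoate
Conditions: Dess–Martin periodinane, CH2Cl2, rt
Reagents that add atoms: none
Why: Dess–Martin oxidation of the primary alcohol to an aldehyde that has no α-hydrogen and therefore cannot enolise or eliminate the β-silyloxy group.

Step 7
Reactants: 9 (2E,6R)-6-(TBSO)-3,7,7-trimethyl-8-oxooct-2-en-1-yl 2,2-dimethylpropanoate; 10 dimethyl (2-oxobutyl)phosphonate
Product: 11 (2E,6R,8E)-6-(TBSO)-3,7,7-trimethyl-10-oxododeca-2,8-dien-1-yl 2,2-dimethylpropanoate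
Conditions: Ba(OH)2·8H2O, THF/H2O (40:1), rt
Reagents that add atoms: none
Why: Horner–Wadsworth–Emmons olefination of the non-enolisable α-quaternary aldehyde with the β-keto phosphonate anion, which gives the (E)-enone and brings in C6, C7, C8 and C17.

Step 8
Reactants: 11 (2E,6R,8E)-6-(TBSO)-3,7,7-trimethyl-10-oxododeca-2,8-dien-1-yl 2,2-dimethylpropanoate
Product: 12 (2E,6R,8E,10Z)-6,10-bis(TBSO)-3,7,7-trimethyldodeca-2,8,10-trien-1-yl 2,2-dimethylpropanoate
Conditions: TBSOTf, Et3N, CH2Cl2, −78 °C to 0 °C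
Reagents that add atoms: tert-butyldimethylsilyl trifluoromethanesulfonate, CC(C)(C)[Si](C)(C)OS(=O)(=O)C(F)(F)F
Why: Soft enolisation (silyl triflate and amine) at the only enolisable position, the ethyl CH2, where minimised allylic strain favours the (Z)-silyl enol ether and so a 2-silyloxy-1,3-diene with its terminal methyl pointing outward.

Step 9
Reactants: 12 (2E,6R,8E,10Z)-6,10-bis(TBSO)-3,7,7-trimethyldodeca-2,8,10-trien-1-yl 2,2-dimethylpropanoate
Product: 13 (2E,6R,8E,10Z)-6,10-bis(TBSO)-3,7,7-trimethyldodeca-2,8,10-trien-1-ol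
Conditions: i-Bu2AlH (2.5 equiv), CH2Cl2, −78 °C; aq. potassium sodium tartrate
Reagents that add atoms: none
Why: Reductive cleavage of the pivalate by the aluminium hydride at low temperature, conditions to which the silyl ether and the silyl dienol ether are inert.

Step 10
Reactants: 13 (2E,6R,8E,10Z)-6,10-bis(TBSO)-3,7,7-trimethyldodeca-2,8,10-trien-1-ol
Product: 14 (2E,6R,8E,10Z)-6,10-bis(TBSO)-3,7,7-trimethyldodeca-2,8,10-trienal
Conditions: MnO2 (activated, excess), CH2Cl2, rt
Reagents that add atoms: none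
Why: Allylic oxidation with MnO2, which is neutral and heterogeneous, so that the (2E) geometry and the acid-labile silyl dienol ether persist.

Step 11
Reactants: 14 (2E,6R,8E,10Z)-6,10-bis(TBSO)-3,7,7-trimethyldodeca-2,8,10-trienal
Product: 15 (3R,5S,8S,9R,10R)-3,7-bis(TBSO)-12,13,14,15,16-pentanorlabd-6-en-11-al
Conditions: PhMe (0.01 M), BHT (cat.), 170 °C, sealed base-washed tube
Reagents that add atoms: none
Why: On heating, the s-cis 2-silyloxy-1,3-diene (C5=C6–C7(OTBS)=C8) adds suprafacially across the tethered (E)-enal (C9=C10) in a concerted, asynchronous [4+2] cycloaddition; the closest known reaction type is the type 1 intramolecular Diels–Alder reaction of 1,7,9-decatrienals, which gives trans-fused octalins with an angular methyl group. Ring B closes as the cyclohexene of the [4+2] itself through the C5–C10 and C8–C9 bonds, and ring A closes at the same time as a six-membered carbocycle through the C5–C10 bond, because the C1–C4 chain joins diene and dienophile in the fused rather than the bridged mode. The C9/C10 relationship (formyl cis to the angular methyl) is fixed by the E geometry of the enal, the trans fusion at C5/C10 by the endo placement of the formyl group over a chair-like tether, and C8 (methyl cis to formyl) by the outward methyl of the (Z)-enol ether; C8 is removed later. The absolute sense comes from C3, whose silyloxy group should take the equatorial site of the chair tether so that only one diene face is attacked. The step needs endo and diene-face selectivity and the C5–C10/C8–C9 pairing against the polarity of the silyloxydiene (its nucleophilic end is C8); the short tether, the geminal methyl groups at C4 (Thorpe–Ingold acceleration) and the use of heat instead of a Lewis acid, which would divert the enol ether into Mukaiyama-type addition, are expected to secure this.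

Step 12
Reactants: 15 (3R,5S,8S,9R,10R)-3,7-bis(TBSO)-12,13,14,15,16-pentanorlabd-6-en-11-al
Product: 16 (3R,5S,8S,9R,10S)-3,7-bis(TBSO)-13,14,15,16-tetranorlabda-6,11-diene
Conditions: Ph3PCH3Br, KOt-Bu, THF, 0 °C to rt
Reagents that add atoms: methyltriphenylphosphonium bromide, C[P+](c1ccccc1)(c1ccccc1)c1ccccc1.[Br-]
Why: Wittig methylenation with the small non-stabilised ylide adds C12 to the hindered aldehyde, and any base-induced epimerisation at C9 can only favour the desired equatorial substituent.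

Step 13
Reactants: 16 (3R,5S,8S,9R,10S)-3,7-bis(TBSO)-13,14,15,16-tetranorlabda-6,11-diene
Product: 17 (3R,5S,8S,9R,10S)-3-(TBSO)-13,14,15,16-tetranorlabd-11-en-7-one
Conditions: Bu4NF (1.1 equiv), AcOH (1.2 equiv), THF, 0 °C
Reagents that add atoms: none
Why: Fluoride-induced desilylation of the silyl enol ether with buffered protonation at C6, which is much faster than attack on the hindered secondary alkyl silyl ether at C3 and leaves C8 untouched (C8 becomes trigonal in the next step).

Step 14
Reactants: 17 (3R,5S,8S,9R,10S)-3-(TBSO)-13,14,15,16-tetranorlabd-11-en-7-one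
Product: 19 (3R,5S,9S,10R)-3-(TBSO)-13,14,15,16-tetranorlabda-7,11-dien-7-yl trifluoromethanesulfonate, via bromomagnesium enolate 18 (not isolated)
Conditions: i-Pr2NMgBr (from EtMgBr and i-Pr2NH), Et2O, rt; then PhNTf2, THF/DMPU, rt
Reagents that add atoms: N-phenylbis(trifluoromethanesulfonimide), O=S(=O)(N(c1ccccc1)S(=O)(=O)C(F)(F)F)C(F)(F)F
Why: Thermodynamic enolisation with the magnesium amide under equilibrating conditions gives the more substituted C7=C8 enolate (which also relieves the syn-axial C17/C20 contact), and O-sulfonylation of this enolate fixes the regiochemistry as the enol triflate.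

Step 15
Reactants: 19 (3R,5S,9S,10R)-3-(TBSO)-13,14,15,16-tetranorlabda-7,11-dien-7-yl trifluoromethanesulfonate
Product: 20 (3R,5S,9R,10R)-3-(TBSO)-13,14,15,16-tetranorlabda-7,11-diene
Conditions: Pd(OAc)2 (5 mol %), PPh3 (10 mol %), HCO2H, n-Bu3N, DMF, 60 °C
Reagents that add atoms: none
Why: Palladium-catalysed formate reduction of the enol triflate, in which zerovalent palladium formed from Pd(OAc)2 and PPh3 inserts into the C7–O bond, formate delivers hydride with loss of CO2 and reductive elimination leaves the alkene at C7=C8.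

Step 16
Reactants: 21 ethyl acetoacetate
Product: 22 ethyl (2E)-3-(trifluoromethanesulfonyloxy)but-2-enoate
Conditions: Tf2O, 25% aq. Me4NOH, hexane, 5 °C
Reagents that add atoms: trifluoromethanesulfonic anhydride, O=S(=O)(OS(=O)(=O)C(F)(F)F)C(F)(F)F
Why: Biphasic O-triflation of the β-keto ester enolate with a non-coordinating tetraalkylammonium counter-ion, which favours the extended non-chelated enolate and hence the (E)-enol triflate.

Step 17
Reactants: 20 (3R,5S,9R,10R)-3-(TBSO)-13,14,15,16-tetranorlabda-7,11-diene; 22 ethyl (2E)-3-(trifluoromethanesulfonyloxy)but-2-enoate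
Product: 24 ethyl (3R,5S,9R,10S,13E)-3-(TBSO)labda-7,13-dien-15-oate, via B-alkyl-9-BBN borane 23 (not isolated)
Conditions: 9-BBN dimer, THF, 0 °C to rt; then 22, PdCl2(dppf) (5 mol %), 3 M aq. K3PO4, THF/DMF, rt to 50 °C
Reagents that add atoms: none
Why: Anti-Markovnikov hydroboration of the monosubstituted alkene by 9-BBN (the trisubstituted 7,8-alkene is inert) followed by B-alkyl Suzuki–Miyaura coupling with the enol triflate, which proceeds with retention and so forms C12–C13 with the 13E geometry.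

Step 18
Reactants: 24 ethyl (3R,5S,9R,10S,13E)-3-(TBSO)labda-7,13-dien-15-oate
Product: 25 (3R,5S,9R,10S,13E)-3-(TBSO)labda-7,13-dien-15-ol
Conditions: i-Bu2AlH (2.5 equiv), CH2Cl2, −78 °C; aq. potassium sodium tartrate
Reagents that add atoms: none
Why: 1,2-Reduction of the α,β-unsaturated ester to the allylic alcohol by the aluminium hydride at low temperature, without effect on the alkenes or the silyl ether.

Step 19
Reactants: 26 12-bromododecan-1-ol
Product: 27 (12-bromododecyloxy)(tert-butyl)dimethylsilane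
Conditions: TBSCl, imidazole, DMF, rt
Reagents that add atoms: tert-butyldimethylsilyl chloride, CC(C)(C)[Si](C)(C)Cl
Why: Standard silylation of an unhindered primary alcohol with the silyl chloride and imidazole.

Step 20
Reactants: 27 (12-bromododecyloxy)(tert-butyl)dimethylsilane; 28 18-bromooctadecanoic acid
Product: 31 30-(TBSO)triacontanoic acid, via Grignard reagent 29 (not isolated), via chloromagnesium 18-bromooctadecanoate 30 (not isolated)
Conditions: 27, Mg, THF, 40 °C; separately 28, MeMgCl (1.0 equiv), THF, −20 °C; combine, Li2CuCl4 (3 mol %), −20 °C to rt; cold 0.5 M HCl work-up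
Reagents that add atoms: none
Why: Copper-catalysed alkyl–alkyl cross-coupling of a primary Grignard reagent with a primary bromide, the acid being masked in the flask as its unreactive magnesium carboxylate, so that C12 and C18 give the C30 chain.

Step 21
Reactants: 25 (3R,5S,9R,10S,13E)-3-(TBSO)labda-7,13-dien-15-ol; 31 30-(TBSO)triacontanoic acid
Product: 32 (3R,5S,9R,10S,13E)-3-(TBSO)labda-7,13-dien-15-yl 30-(TBSO)triacontanoate
Conditions: EDC·HCl, DMAP (cat.), CH2Cl2, rt
Reagents that add atoms: none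
Why: Steglich-type carbodiimide esterification of the unhindered allylic primary alcohol under neutral conditions that do not ionise the allylic system.

Step 22
Reactants: 32 (3R,5S,9R,10S,13E)-3-(TBSO)labda-7,13-dien-15-yl 30-(TBSO)triacontanoate
Product: 33 (3R,5S,9R,10S,13E)-3-hydroxylabda-7,13-dien-15-yl 30-hydroxytriacontanoate
Conditions: HF·pyridine, pyridine/THF, 0 °C to rt
Reagents that add atoms: none
Why: Fluoride-mediated cleavage of both silyl ethers with buffered HF·pyridine, under which the allylic ester and the trisubstituted alkenes should be stable.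

**Compound list**

1 | geranyl acetate, (2E)-3,7-dimethylocta-2,6-dien-1-yl acetate | CC(C)=CCC/C(C)=C/COC(C)=O | starting material
2 | ozonide, (2E)-5-(5,5-dimethyl-1,2,4-trioxolan-3-yl)-3-methylpent-2-en-1-yl acetate | CC1(C)OOC(CC/C(C)=C/COC(C)=O)O1 | intermediate
3 | (2E)-3-methyl-6-oxohex-2-en-1-yl acetate | O=CCC/C(C)=C/COC(C)=O | intermediate
4 | 1-methoxy-2-methyl-1-(trimethylsilyloxy)prop-1-ene | COC(O[Si](C)(C)C)=C(C)C | starting material
5 | methyl (3R,6E)-8-acetoxy-3-hydroxy-2,2,6-trimethyloct-6-enoate | COC(=O)C(C)(C)[C@H](O)CC/C(C)=C/COC(C)=O | intermediate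
6 | methyl (3R,6E)-8-acetoxy-3-[(tert-butyldimethylsilyl)oxy]-2,2,6-trimethyloct-6-enoate | COC(=O)C(C)(C)[C@H](O[Si](C)(C)C(C)(C)C)CC/C(C)=C/COC(C)=O | intermediate
7 | (2E,6R)-6-[(tert-butyldimethylsilyl)oxy]-3,7,7-trimethyloct-2-ene-1,8-diol | OCC(C)(C)[C@H](O[Si](C)(C)C(C)(C)C)CC/C(C)=C/CO | intermediate
8 | (2E,6R)-6-[(tert-butyldimethylsilyl)oxy]-8-hydroxy-3,7,7-trimethyloct-2-en-1-yl 2,2-dimethylpropanoate | CC(C)(C)C(=O)OC/C=C(C)/CC[C@@H](O[Si](C)(C)C(C)(C)C)C(C)(C)CO | intermediate
9 | (2E,6R)-6-[(tert-butyldimethylsilyl)oxy]-3,7,7-trimethyl-8-oxooct-2-en-1-yl 2,2-dimethylpropanoate | CC(C)(C)C(=O)OC/C=C(C)/CC[C@@H](O[Si](C)(C)C(C)(C)C)C(C)(C)C=O | intermediate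
10 | dimethyl (2-oxobutyl)phosphonate | CCC(=O)CP(=O)(OC)OC | starting material
11 | (2E,6R,8E)-6-[(tert-butyldimethylsilyl)oxy]-3,7,7-trimethyl-10-oxododeca-2,8-dien-1-yl 2,2-dimethylpropanoate | CC(C)(C)C(=O)OC/C=C(C)/CC[C@@H](O[Si](C)(C)C(C)(C)C)C(C)(C)/C=C/C(=O)CC | intermediate
12 | (2E,6R,8E,10Z)-6,10-bis[(tert-butyldimethylsilyl)oxy]-3,7,7-trimethyldodeca-2,8,10-trien-1-yl 2,2-dimethylpropanoate | CC(C)(C)C(=O)OC/C=C(C)/CC[C@@H](O[Si](C)(C)C(C)(C)C)C(C)(C)/C=C/C(O[Si](C)(C)C(C)(C)C)=C/C | intermediate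
13 | (2E,6R,8E,10Z)-6,10-bis[(tert-butyldimethylsilyl)oxy]-3,7,7-trimethyldodeca-2,8,10-trien-1-ol | OC/C=C(C)/CC[C@@H](O[Si](C)(C)C(C)(C)C)C(C)(C)/C=C/C(O[Si](C)(C)C(C)(C)C)=C/C | intermediate
14 | (2E,6R,8E,10Z)-6,10-bis[(tert-butyldimethylsilyl)oxy]-3,7,7-trimethyldodeca-2,8,10-trienal (cycloaddition precursor) | O=C/C=C(C)/CC[C@@H](O[Si](C)(C)C(C)(C)C)C(C)(C)/C=C/C(O[Si](C)(C)C(C)(C)C)=C/C | intermediate
15 | (3R,5S,8S,9R,10R)-3,7-bis(TBSO)-12,13,14,15,16-pentanorlabd-6-en-11-al; trans-decalin with 9-CHO, 8-CH3, 10-CH3 and 3-OTBS on one face | C[C@@H]1C(O[Si](C)(C)C(C)(C)C)=C[C@@H]2C(C)(C)[C@H](O[Si](C)(C)C(C)(C)C)CC[C@@]2(C)[C@@H]1C=O | intermediate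
16 | (3R,5S,8S,9R,10S)-3,7-bis(TBSO)-13,14,15,16-tetranorlabda-6,11-diene | C[C@@H]1C(O[Si](C)(C)C(C)(C)C)=C[C@@H]2C(C)(C)[C@H](O[Si](C)(C)C(C)(C)C)CC[C@@]2(C)[C@@H]1C=C | intermediate
17 | (3R,5S,8S,9R,10S)-3-(TBSO)-13,14,15,16-tetranorlabd-11-en-7-one | C[C@@H]1C(=O)C[C@@H]2C(C)(C)[C@H](O[Si](C)(C)C(C)(C)C)CC[C@@]2(C)[C@@H]1C=C | intermediate
18 | bromomagnesium C7=C8 enolate of 17 | CC1=C(O[Mg]Br)C[C@@H]2C(C)(C)[C@H](O[Si](C)(C)C(C)(C)C)CC[C@@]2(C)[C@@H]1C=C | intermediate
19 | (3R,5S,9S,10R)-3-(TBSO)-13,14,15,16-tetranorlabda-7,11-dien-7-yl trifluoromethanesulfonate | CC1=C(OS(=O)(=O)C(F)(F)F)C[C@@H]2C(C)(C)[C@H](O[Si](C)(C)C(C)(C)C)CC[C@@]2(C)[C@@H]1C=C | intermediate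
20 | (3R,5S,9R,10R)-3-(TBSO)-13,14,15,16-tetranorlabda-7,11-diene | CC1=CC[C@@H]2C(C)(C)[C@H](O[Si](C)(C)C(C)(C)C)CC[C@@]2(C)[C@@H]1C=C | intermediate
21 | ethyl acetoacetate | CCOC(=O)CC(C)=O | starting material
22 | ethyl (2E)-3-(trifluoromethanesulfonyloxy)but-2-enoate | CCOC(=O)/C=C(C)/OS(=O)(=O)C(F)(F)F | intermediate
23 | 9-[(3R,5S,9R,10S)-3-(TBSO)-13,14,15,16-tetranorlabd-7-en-12-yl]-9-borabicyclo[3.3.1]nonane | CC1=CC[C@@H]2C(C)(C)[C@H](O[Si](C)(C)C(C)(C)C)CC[C@@]2(C)[C@@H]1CCB1C2CCCC1CCC2 | intermediate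
24 | ethyl (3R,5S,9R,10S,13E)-3-(TBSO)labda-7,13-dien-15-oate | CC1=CC[C@@H]2C(C)(C)[C@H](O[Si](C)(C)C(C)(C)C)CC[C@@]2(C)[C@@H]1CC/C(C)=C/C(=O)OCC | intermediate
25 | (3R,5S,9R,10S,13E)-3-(TBSO)labda-7,13-dien-15-ol | CC1=CC[C@@H]2C(C)(C)[C@H](O[Si](C)(C)C(C)(C)C)CC[C@@]2(C)[C@@H]1CC/C(C)=C/CO | intermediate
26 | 12-bromododecan-1-ol | BrCCCCCCCCCCCCO | starting material
27 | (12-bromododecyloxy)(tert-butyl)dimethylsilane | BrCCCCCCCCCCCCO[Si](C)(C)C(C)(C)C | intermediate
28 | 18-bromooctadecanoic acid | OC(=O)CCCCCCCCCCCCCCCCCBr | starting material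
29 | 12-[(tert-butyldimethylsilyl)oxy]dodecylmagnesium bromide | Br[Mg]CCCCCCCCCCCCO[Si](C)(C)C(C)(C)C | intermediate
30 | chloromagnesium 18-bromooctadecanoate | Cl[Mg]OC(=O)CCCCCCCCCCCCCCCCCBr | intermediate
31 | 30-[(tert-butyldimethylsilyl)oxy]triacontanoic acid | OC(=O)CCCCCCCCCCCCCCCCCCCCCCCCCCCCCO[Si](C)(C)C(C)(C)C | intermediate
32 | (3R,5S,9R,10S,13E)-3-(TBSO)labda-7,13-dien-15-yl 30-(TBSO)triacontanoate | CC1=CC[C@@H]2C(C)(C)[C@H](O[Si](C)(C)C(C)(C)C)CC[C@@]2(C)[C@@H]1CC/C(C)=C/COC(=O)CCCCCCCCCCCCCCCCCCCCCCCCCCCCCO[Si](C)(C)C(C)(C)C | intermediate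
33 | (3R,5S,9R,10S,13E)-3-hydroxylabda-7,13-dien-15-yl 30-hydroxytriacontanoate, i.e. (2E)-5-[(1R,4aS,6R,8aS)-6-hydroxy-2,5,5,8a-tetramethyl-1,4,4a,5,6,7,8,8a-octahydronaphthalen-1-yl]-3-methylpent-2-en-1-yl 30-hydroxytriacontanoate | CC1=CC[C@@H]2C(C)(C)[C@H](O)CC[C@@]2(C)[C@@H]1CC/C(C)=C/COC(=O)CCCCCCCCCCCCCCCCCCCCCCCCCCCCCO | target

**Step count and risks**

Total step count: 22. Longest linear sequence: 19 steps (steps 1–15, 17, 18, 21, 22); steps 16, 19 and 20 make the two coupling partners.

Most likely to fail, step 11. At the temperature that a polarity-mismatched diene demands, the endo (trans-fusion) and diene-face preferences may erode, the enal may isomerise E/Z through its dienol, and the silyl enol ether may be lost. The fallback sets out from 11 and comes back at 17: the C7 oxygen is carried as a triflate, which cannot act as a Mukaiyama donor, so the cyclisation can be run with a Lewis acid at low temperature. Deprotonation of 11 with KN(SiMe3)2 and O-sulfonylation with PhNTf2 should give the (10Z)-dienyl triflate F1. i-Bu2AlH at −78 °C frees the allylic alcohol F2, and MnO2 gives the trienal F3. Me2AlCl in CH2Cl2 (−78 to −20 °C) should then close both rings to the triflyloxy aldehyde F4. Wittig methylenation gives the vinyl compound F5, MeLi cuts its S–O bond to the lithium enolate F6, and protonation with AcOH at −78 °C returns ketone 17.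

Second, step 14. Equilibration of the magnesium enolate may be incomplete, so that kinetic C6 deprotonation leaks through to the 6,7-enol triflate, or the magnesium enolate may be sulfonylated sluggishly. The fallback sets out from 17 and comes back at 20, and replaces enolate trapping by an anti elimination. NaOMe in MeOH epimerises C8 to the equatorial-methyl ketone F7. LiBH(s-Bu)3 at −78 °C attacks equatorially to give the axial C7 alcohol F8. POCl3 in pyridine then eliminates through the anti-periplanar axial C8–H towards the more substituted alkene, giving 20.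

Third, step 2. Enantiofacial control by the stoichiometric boron promoter may be insufficient with this aldehyde, or its sense may be opposite to the one assumed. The fallback sets out from 3 (with 4) and comes back at 5, and moves the stereo-defining event to a catalytic hydrogenation. BF3·OEt2-mediated Mukaiyama aldol gives the racemic aldol F9, and Dess–Martin oxidation gives the β-keto ester F10. Hydrogenation with RuCl2[(R)-BINAP] and H2 in MeOH is expected, by analogy with simple β-keto esters, to return the (3R)-alcohol 5, the allylic acetate alkene being inert to this catalyst.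

**Further compounds**

F1 | step 11 | (2E,6R,8E,10Z)-6-(TBSO)-3,7,7-trimethyl-10-(trifluoromethanesulfonyloxy)dodeca-2,8,10-trien-1-yl 2,2-dimethylpropanoate | CC(C)(C)C(=O)OC/C=C(C)/CC[C@@H](O[Si](C)(C)C(C)(C)C)C(C)(C)/C=C/C(OS(=O)(=O)C(F)(F)F)=C/C
F2 | step 11 | (2E,6R,8E,10Z)-6-(TBSO)-3,7,7-trimethyl-10-(trifluoromethanesulfonyloxy)dodeca-2,8,10-trien-1-ol | OC/C=C(C)/CC[C@@H](O[Si](C)(C)C(C)(C)C)C(C)(C)/C=C/C(OS(=O)(=O)C(F)(F)F)=C/C
F3 | step 11 | (2E,6R,8E,10Z)-6-(TBSO)-3,7,7-trimethyl-10-(trifluoromethanesulfonyloxy)dodeca-2,8,10-trienal | O=C/C=C(C)/CC[C@@H](O[Si](C)(C)C(C)(C)C)C(C)(C)/C=C/C(OS(=O)(=O)C(F)(F)F)=C/C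
F4 | step 11 | (3R,5S,8S,9R,10R)-3-(TBSO)-7-(trifluoromethanesulfonyloxy)-12,13,14,15,16-pentanorlabd-6-en-11-al | C[C@@H]1C(OS(=O)(=O)C(F)(F)F)=C[C@@H]2C(C)(C)[C@H](O[Si](C)(C)C(C)(C)C)CC[C@@]2(C)[C@@H]1C=O
F5 | step 11 | (3R,5S,8S,9R,10S)-3-(TBSO)-7-(trifluoromethanesulfonyloxy)-13,14,15,16-tetranorlabda-6,11-diene | C[C@@H]1C(OS(=O)(=O)C(F)(F)F)=C[C@@H]2C(C)(C)[C@H](O[Si](C)(C)C(C)(C)C)CC[C@@]2(C)[C@@H]1C=C
F6 | step 11 | lithium (3R,5S,8S,9R,10S)-3-(TBSO)-13,14,15,16-tetranorlabda-6,11-dien-7-olate | C[C@@H]1C(O[Li])=C[C@@H]2C(C)(C)[C@H](O[Si](C)(C)C(C)(C)C)CC[C@@]2(C)[C@@H]1C=C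
F7 | step 14 | (3R,5S,8R,9R,10S)-3-(TBSO)-13,14,15,16-tetranorlabd-11-en-7-one | C[C@H]1C(=O)C[C@@H]2C(C)(C)[C@H](O[Si](C)(C)C(C)(C)C)CC[C@@]2(C)[C@@H]1C=C
F8 | step 14 | (3R,5S,7S,8R,9R,10S)-3-(TBSO)-13,14,15,16-tetranorlabd-11-en-7-ol | C[C@H]1[C@@H](O)C[C@@H]2C(C)(C)[C@H](O[Si](C)(C)C(C)(C)C)CC[C@@]2(C)[C@@H]1C=C
F9 | step 2 | racemic methyl (6E)-8-acetoxy-3-hydroxy-2,2,6-trimethyloct-6-enoate | COC(=O)C(C)(C)C(O)CC/C(C)=C/COC(C)=O
F10 | step 2 | methyl (6E)-8-acetoxy-2,2,6-trimethyl-3-oxooct-6-enoate | COC(=O)C(C)(C)C(=O)CC/C(C)=C/COC(C)=O
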